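The ring carbons are numbered C1 (bearing the exocyclic methylene) to C14 (hydroperoxide), with the epoxide at C4/C5, the carbinol at C11 and the δ-lactone ring O–C16(=O)–C15–C8–C9–C10. The route rests on removing this lactone bridge as a propionate unit. The key step exploits the anti C10–O/C11–OH pattern beside the C15–C8 bond, the mark of a carboxylate-opened trans-epoxide. An Ireland–Claisen rearrangement of an acyclic, epoxyfarnesol-derived (R)-allylic propionate forms C15–C8 with chirality transfer. The carboxylate then opens the Sharpless-derived (10S,11S)-epoxide at C10 in the same flask, closing the lactone and fixing C15, C8, C10 and C11. Ring-closing metathesis and a singlet-oxygen ene reaction complete the carbocycle and the hydroperoxide.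

Key step: step 5

Remark: (2E,6E)-farnesol and (R)-but-3-en-2-ol are taken as commercial; C17, C18, C19 and C20 are the methyl carbons on C15, C5, C11 and C1; acyclic intermediates keep the target numbering; the C6=C7 geometry of 16 is immaterial and is drawn E.

Step 1
Reactants: 1 (2E,6E)-farnesol
Product: 2 (2S,3S)-2,3-epoxyfarnesol
Conditions: Ti(OiPr)4 (10 mol%), L-(+)-diethyl tartrate (12 mol%), t-BuOOH, 4 Å MS, CH2Cl2, −20 °C
Reagents that add atoms: tert-butyl hydroperoxide, CC(C)(C)OO
Why: Katsuki–Sharpless asymmetric epoxidation acts only on the allylic-alcohol alkene, and L-(+)-diethyl tartrate sets both new centres as (2S,3S), i.e. (10S,11S) in target numbering, by reagent control.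

Step 2
Reactants: 2 (2S,3S)-2,3-epoxyfarnesol
Product: 4 (2S,3S)-2-[(3E)-4,8-dimethylnona-3,7-dien-1-yl]-2-methyl-3-(prop-2-en-1-yl)oxirane, via epoxyfarnesyl triflate 3 (not isolated)
Conditions: Tf2O, 2,6-lutidine, CH2Cl2, −78 °C; then CH2=CHMgBr, CuBr·SMe2 (10 mol%), THF, −78 to −40 °C
Reagents that add atoms: vinylmagnesium bromide, C=C[Mg]Br
Why: Copper-catalysed Grignard coupling displaces the primary triflate much faster than the trisubstituted oxirane is opened (epoxy sulfonate coupling), so C9 gains a vinyl group while both epoxide centres stay untouched.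

Step 3
Reactants: 5 (R)-but-3-en-2-ol
Product: 6 (R)-but-3-en-2-yl propanoate
Conditions: (EtCO)2O, Et3N, DMAP (cat.), CH2Cl2, 0 to 23 °C
Reagents that add atoms: propionic anhydride, CCC(=O)OC(=O)CC
Why: DMAP-catalysed O-acylation of the secondary alcohol does not break the carbinol C–O bond, so the (R) configuration is retained.

Step 4
Reactants: 4 allyl epoxide; 6 (R)-but-3-en-2-yl propanoate
Product: 7 (2R,3E)-5-[(2S,3S)-3-[(3E)-4,8-dimethylnona-3,7-dien-1-yl]-3-methyloxiran-2-yl]pent-3-en-2-yl propanoate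
Conditions: second-generation Hoveyda–Grubbs catalyst RuCl2(1,3-dimesitylimidazolidin-2-ylidene)(=CH-C6H4-2-OiPr) (5 mol%), 6 (3 equiv), CH2Cl2, 40 °C
Reagents that add atoms: none
Why: Olefin cross-metathesis between the terminal alkene of 4 and an excess of the slowly homodimerizing secondary allylic ester should give the (E)-1,2-disubstituted alkene under thermodynamic control, with the trisubstituted alkenes and the carbinol centre inert.

Step 5
Reactants: 7 (R)-allylic propionate
Product: 11 (3S,4S,6R)-6-[(2S,5E)-2-hydroxy-6,10-dimethylundeca-5,9-dien-2-yl]-3-methyl-4-[(1E)-prop-1-en-1-yl]oxan-2-one, via silyl ketene acetal 8 (not isolated), via trimethylsilyl ester 9 (not isolated), via tetrabutylammonium carboxylate 10 (not isolated)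
Conditions: LiN(iPr)2, Me3SiCl/Et3N, THF, −78 to 40 °C; then Bu4NF, THF, 60 °C; aq. NH4Cl
Reagents that add atoms: none
Why: LiN(iPr)2 in THF gives the (E)-silyl ketene acetal 8, which undergoes the Ireland–Claisen [3,3]-sigmatropic rearrangement through a chair transition state to silyl ester 9, forming C15–C8; fluoride then frees carboxylate 10, whose oxygen attacks C10 of the oxirane to form O–C10. The closest known reaction types are the Ireland–Claisen rearrangement of secondary (E)-allylic propionates and the lactonization of 5,6-epoxy carboxylic acids. The δ-lactone closes by 6-exo-tet SN2 opening of the oxirane. C8 is set by 1,3-chirality transfer from the (R)-carbinol (its methyl equatorial in the chair), C15 by the ketene acetal geometry (methyl anti to the C9 branch), C10 by inversion of the (10S)-epoxide carbon and C11 by retention of the Sharpless-set centre. The step needs attack at C10 and not 7-endo attack at the tertiary C11, which the non-acidic carboxylate conditions should secure (SN2 at the less substituted carbon, smaller ring), while the acyclic (E)-alkene with an equatorial carbinol methyl secures the chair.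

Step 6
Reactants: 11 propenyl lactone
Product: 12 (3S,4S,6R)-6-[(2S,5E,9E)-2,11-dihydroxy-6,10-dimethylundeca-5,9-dien-2-yl]-3-methyl-4-[(1E)-prop-1-en-1-yl]oxan-2-one
Conditions: SeO2 (cat.), t-BuOOH, salicylic acid (cat.), CH2Cl2, 23 °C
Reagents that add atoms: tert-butyl hydroperoxide, CC(C)(C)OO
Why: SeO2-catalysed allylic hydroxylation (ene reaction followed by [2,3]-sigmatropic shift) should attack the (E)-methyl group of the terminal trisubstituted alkene, the most accessible electron-rich site as in polyprenyl chains, giving the (E)-allylic alcohol at C6 without creating a stereocentre.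

Step 7
Reactants: 12 allylic alcohol
Product: 13 (3S,4S,6R)-6-[(2S,5E)-2-hydroxy-8-[(2S,3S)-3-(hydroxymethyl)-3-methyloxiran-2-yl]-6-methyloct-5-en-2-yl]-3-methyl-4-[(1E)-prop-1-en-1-yl]oxan-2-one
Conditions: Ti(OiPr)4, L-(+)-diethyl tartrate, t-BuOOH, 4 Å MS, CH2Cl2, −20 °C
Reagents that add atoms: tert-butyl hydroperoxide, CC(C)(C)OO
Why: A second Katsuki–Sharpless epoxidation with L-(+)-diethyl tartrate epoxidizes only the alkene of the new primary allylic alcohol and sets (4S,5S) by reagent control, independent of the remote stereocentres.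

Step 8
Reactants: 13 epoxy alcohol
Product: 14 epoxy aldehyde (C6 aldehyde of 13)
Conditions: Dess–Martin periodinane, NaHCO3, CH2Cl2, 0 to 23 °C
Reagents that add atoms: none
Why: Dess–Martin oxidation of the primary epoxy alcohol under buffered conditions leaves the tertiary alcohol, the lactone and the oxirane intact, and the quaternary C5 cannot epimerize.

Step 9
Reactants: 14 epoxy aldehyde
Product: 15 (3S,4S,6R)-6-[(2S,5E)-8-[(2S,3S)-3-ethenyl-3-methyloxiran-2-yl]-2-hydroxy-6-methyloct-5-en-2-yl]-3-methyl-4-[(1E)-prop-1-en-1-yl]oxan-2-one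
Conditions: Ph3PCH3Br, KN(SiMe3)2, THF, −78 to 0 °C
Reagents that add atoms: methyltriphenylphosphonium bromide, C[P+](c1ccccc1)(c1ccccc1)c1ccccc1.[Br-]
Why: Wittig methylenation of the highly electrophilic epoxy aldehyde at low temperature outpaces any reaction of the ylide with the lactone and creates no stereocentre.

Step 10
Reactants: 15 vinyl epoxide diene
Product: 16 macrocyclic alkene (C6=C7 in the 14-membered ring)
Conditions: second-generation Grubbs catalyst RuCl2(1,3-dimesitylimidazolidin-2-ylidene)(PCy3)(=CHPh) (10 mol%), 1,4-benzoquinone (cat.), toluene (1 mM), 80 °C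
Reagents that add atoms: none
Why: Ring-closing metathesis joins C6 and C7 with loss of propene; the trisubstituted alkene is inert, smaller rings are excluded because they would contain a trans-fused oxirane, and the geometry of the new alkene is irrelevant because it is reduced next.

Step 11
Reactants: 16 macrocyclic alkene
Product: 17 saturated bridged macrocycle (C6–C7 single bond)
Conditions: 2-nitrobenzenesulfonyl hydrazide, Et3N, CH2Cl2, 23 °C
Reagents that add atoms: none
Why: Diimide generated from the sulfonyl hydrazide transfers two hydrogens suprafacially to the 1,2-disubstituted alkene far faster than to the trisubstituted one and cannot hydrogenolyse the allylic oxirane; C8 becomes (R) by CIP with unchanged geometry.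

Step 12
Reactants: 17 saturated bridged macrocycle
Product: 18 target hydroperoxide CNP0319766.2
Conditions: O2, visible light, tetraphenylporphyrin (cat.), CH2Cl2, 0 °C
Reagents that add atoms: dioxygen, O=O
Why: Schenck ene reaction of singlet oxygen with the only alkene: the cis effect directs hydrogen abstraction to the C20 methyl, whose C–H bonds can always align with the π-system, giving the exocyclic alkene and the C14–O bond, and oxygen is expected to add to the exposed outer face of the lactone-bridged ring to set C14 as (S) under substrate control.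

Compound list
1 | (2E,6E)-farnesol, (2E,6E)-3,7,11-trimethyldodeca-2,6,10-trien-1-ol | OC/C=C(\C)CC/C=C(\C)CCC=C(C)C | starting material
2 | (2S,3S)-2,3-epoxyfarnesol, [(2S,3S)-3-[(3E)-4,8-dimethylnona-3,7-dien-1-yl]-3-methyloxiran-2-yl]methanol | OC[C@@H]1O[C@@]1(C)CC/C=C(\C)CCC=C(C)C | intermediate
3 | epoxyfarnesyl triflate, trifluoromethanesulfonate ester of 2 with unchanged (2S,3S) oxirane | O=S(=O)(OC[C@@H]1O[C@@]1(C)CC/C=C(\C)CCC=C(C)C)C(F)(F)F | intermediate (not isolated)
4 | (2S,3S)-2-[(3E)-4,8-dimethylnona-3,7-dien-1-yl]-2-methyl-3-(prop-2-en-1-yl)oxirane | C=CC[C@@H]1O[C@@]1(C)CC/C=C(\C)CCC=C(C)C | intermediate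
5 | (R)-but-3-en-2-ol | C[C@@H](O)C=C | starting material
6 | (R)-but-3-en-2-yl propanoate | CCC(=O)O[C@H](C)C=C | intermediate
7 | (2R,3E)-5-[(2S,3S)-3-[(3E)-4,8-dimethylnona-3,7-dien-1-yl]-3-methyloxiran-2-yl]pent-3-en-2-yl propanoate | CCC(=O)O[C@H](C)/C=C/C[C@@H]1O[C@@]1(C)CC/C=C(\C)CCC=C(C)C | intermediate
8 | (E)-trimethylsilyl ketene acetal of 7 (C17 methyl cis to the allylic oxygen, trans to OSiMe3) | C/C=C(\O[C@H](C)/C=C/C[C@@H]1O[C@@]1(C)CC/C=C(\C)CCC=C(C)C)O[Si](C)(C)C | intermediate (not isolated)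
9 | trimethylsilyl (2S,3S,4E)-3-{[(2S,3S)-3-[(3E)-4,8-dimethylnona-3,7-dien-1-yl]-3-methyloxiran-2-yl]methyl}-2-methylhex-4-enoate | C/C=C/[C@H](C[C@@H]1O[C@@]1(C)CC/C=C(\C)CCC=C(C)C)[C@H](C)C(=O)O[Si](C)(C)C | intermediate (not isolated)
10 | tetrabutylammonium (2S,3S,4E)-3-{[(2S,3S)-3-[(3E)-4,8-dimethylnona-3,7-dien-1-yl]-3-methyloxiran-2-yl]methyl}-2-methylhex-4-enoate | C/C=C/[C@H](C[C@@H]1O[C@@]1(C)CC/C=C(\C)CCC=C(C)C)[C@H](C)C(=O)[O-].CCCC[N+](CCCC)(CCCC)CCCC | intermediate (not isolated)
11 | (3S,4S,6R)-6-[(2S,5E)-2-hydroxy-6,10-dimethylundeca-5,9-dien-2-yl]-3-methyl-4-[(1E)-prop-1-en-1-yl]oxan-2-one | C/C=C/[C@@H]1C[C@@H](OC(=O)[C@H]1C)[C@@](C)(O)CC/C=C(\C)CCC=C(C)C | intermediate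
12 | (3S,4S,6R)-6-[(2S,5E,9E)-2,11-dihydroxy-6,10-dimethylundeca-5,9-dien-2-yl]-3-methyl-4-[(1E)-prop-1-en-1-yl]oxan-2-one | C/C=C/[C@@H]1C[C@@H](OC(=O)[C@H]1C)[C@@](C)(O)CC/C=C(\C)CC/C=C(\C)CO | intermediate
13 | (3S,4S,6R)-6-[(2S,5E)-2-hydroxy-8-[(2S,3S)-3-(hydroxymethyl)-3-methyloxiran-2-yl]-6-methyloct-5-en-2-yl]-3-methyl-4-[(1E)-prop-1-en-1-yl]oxan-2-one | C/C=C/[C@@H]1C[C@@H](OC(=O)[C@H]1C)[C@@](C)(O)CC/C=C(\C)CC[C@@H]1O[C@@]1(C)CO | intermediate
14 | (2R,3S)-3-[(3E,7S)-7-hydroxy-3-methyl-7-[(2R,4S,5S)-5-methyl-6-oxo-4-[(1E)-prop-1-en-1-yl]oxan-2-yl]oct-3-en-1-yl]-2-methyloxirane-2-carbaldehyde (geometry of 13; 2R by CIP only) | C/C=C/[C@@H]1C[C@@H](OC(=O)[C@H]1C)[C@@](C)(O)CC/C=C(\C)CC[C@@H]1O[C@@]1(C)C=O | intermediate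
15 | (3S,4S,6R)-6-[(2S,5E)-8-[(2S,3S)-3-ethenyl-3-methyloxiran-2-yl]-2-hydroxy-6-methyloct-5-en-2-yl]-3-methyl-4-[(1E)-prop-1-en-1-yl]oxan-2-one | C/C=C/[C@@H]1C[C@@H](OC(=O)[C@H]1C)[C@@](C)(O)CC/C=C(\C)CC[C@@H]1O[C@@]1(C)C=C | intermediate
16 | bridged macrocycle: 14-membered carbocycle with C14=C1 (E, methyl C20 on C1) and C6=C7 alkenes, (4S,5S)-oxirane (methyl C18 on C5), (11S)-carbinol (methyl C19), δ-lactone C10–O–C16(=O)–C15(methyl C17)–C8; 8S (CIP only), 10R, 15S | C1[C@@H]2O[C@@]2(C)/C=C/[C@@H]2C[C@@H](OC(=O)[C@H]2C)[C@@](C)(O)CC/C=C(\C)C1 | intermediate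
17 | bridged macrocycle as 16 with C6–C7 saturated; (4S,5S,8R,10R,11S,15S), (E)-C14=C1 | C1[C@@H]2O[C@@]2(C)CC[C@@H]2C[C@@H](OC(=O)[C@H]2C)[C@@](C)(O)CC/C=C(\C)C1 | intermediate
18 | CNP0319766.2: (4S,5S,8R,10R,11S,14S,15S)-4,5-epoxy-14-hydroperoxy-11-hydroxy macrocycle with exocyclic C1=C20 methylene and δ-lactone C10–O–C16(=O)–C15–C8 | C=C1CC[C@@H]2O[C@@]2(C)CC[C@@H]2C[C@@H](OC(=O)[C@H]2C)[C@@](C)(O)CC[C@@H]1OO | target

Total step count: 12
Longest linear sequence: 11 steps (1 → 2 → 4 → 7 → 11 → 12 → 13 → 14 → 15 → 16 → 17 → 18; step 3 prepares ester 6)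

Steps most likely to fail

Step 12. Oxygen delivery at C14 may show poor facial selectivity on the conformationally mobile macrocyclic alkene, and hydrogen abstraction from C13 may compete. The fallback sets out from 17 and comes back at 18. The photooxygenation is still used to place oxygen at C14, and the configuration is then set by a reagent. The crude mixture of 18 and its C14 epimer, the (14R)-hydroperoxide F4, is reduced with PPh3 to the epimeric allylic alcohols F5. These are oxidized with Dess–Martin periodinane to the α-methylene ketone F6. Reduction with catecholborane and the (S)-2-methyl-CBS-oxazaborolidine (alkenyl group as the large substituent) should give the (14R)-allylic alcohol F7. MsCl/Et3N at −20 °C gives the methanesulfonate F8, and displacement with anhydrous H2O2 in Et2O at low temperature (SN2, inversion) returns to 18.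

Step 10. Catalyst loading may be slow on both hindered alkenes (propenyl on the tertiary C8, vinyl on the quaternary C5), so that oligomerization outruns ring closure. The fallback sets out from 14 and comes back at 16 by relay ring-closing metathesis. Aldehyde 14 is olefinated with the ylide from (hex-5-en-1-yl)triphenylphosphonium bromide (KN(SiMe3)2, THF, −78 °C) to give the relay triene F3. The second-generation Grubbs catalyst loads on the unhindered terminal alkene of F3, expels cyclopentene and is thereby placed on C6. Ring closure onto the propenyl group then gives 16.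

Step 5. Chloride may open the oxirane during silylation, and closure of the carboxylate onto the trisubstituted oxirane may be slow. The fallback sets out from 4 and 5 and comes back at 11, avoiding both silyl chloride and strong base. Cross-metathesis of 4 with 5 (catalyst of step 4) gives the (2R,3E)-allylic alcohol F1. Eschenmoser–Claisen rearrangement with 1,1-dimethoxy-N,N-dimethylpropan-1-amine (xylene, 140 °C) gives the γ,δ-unsaturated dimethylamide F2 by the same chair-controlled chirality transfer. Camphorsulfonic acid in wet THF then lets the amide oxygen open the oxirane at C10 and hydrolyses the resulting iminium ether to lactone 11.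

Further compounds
F1 | step 5 | (2R,3E)-5-[(2S,3S)-3-[(3E)-4,8-dimethylnona-3,7-dien-1-yl]-3-methyloxiran-2-yl]pent-3-en-2-ol | C[C@@H](O)/C=C/C[C@@H]1O[C@@]1(C)CC/C=C(\C)CCC=C(C)C
F2 | step 5 | (2S,3S,4E)-3-{[(2S,3S)-3-[(3E)-4,8-dimethylnona-3,7-dien-1-yl]-3-methyloxiran-2-yl]methyl}-N,N,2-trimethylhex-4-enamide | C/C=C/[C@H](C[C@@H]1O[C@@]1(C)CC/C=C(\C)CCC=C(C)C)[C@H](C)C(=O)N(C)C
F3 | step 10 | (3S,4S,6R)-6-[(2S,5E)-8-[(2S,3S)-3-[(1Z)-hepta-1,6-dien-1-yl]-3-methyloxiran-2-yl]-2-hydroxy-6-methyloct-5-en-2-yl]-3-methyl-4-[(1E)-prop-1-en-1-yl]oxan-2-one | C/C=C/[C@@H]1C[C@@H](OC(=O)[C@H]1C)[C@@](C)(O)CC/C=C(\C)CC[C@@H]1O[C@@]1(C)/C=C\CCCC=C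
F4 | step 12 | C14 epimer of 18, the (14R)-hydroperoxide | C=C1CC[C@@H]2O[C@@]2(C)CC[C@@H]2C[C@@H](OC(=O)[C@H]2C)[C@@](C)(O)CC[C@H]1OO
F5 | step 12 | C14-epimeric allylic alcohols (14-hydroxy analogue of 18, both epimers) | C=C1CC[C@@H]2O[C@@]2(C)CC[C@@H]2C[C@@H](OC(=O)[C@H]2C)[C@@](C)(O)CCC1O
F6 | step 12 | α-methylene ketone (14-oxo analogue of 18) | C=C1CC[C@@H]2O[C@@]2(C)CC[C@@H]2C[C@@H](OC(=O)[C@H]2C)[C@@](C)(O)CCC1=O
F7 | step 12 | (14R)-allylic alcohol (14-hydroxy analogue of 18 with inverted C14) | C=C1CC[C@@H]2O[C@@]2(C)CC[C@@H]2C[C@@H](OC(=O)[C@H]2C)[C@@](C)(O)CC[C@H]1O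
F8 | step 12 | (14R)-methanesulfonate of F7 | C=C1CC[C@@H]2O[C@@]2(C)CC[C@@H]2C[C@@H](OC(=O)[C@H]2C)[C@@](C)(O)CC[C@H]1OS(C)(=O)=O
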